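## Retrosynthetic overview

1. The target comes from a macrocyclic C3 enone by CBS reduction (sets C3), benzoylation, and a final peracid epoxidation of the E‑1(10) alkene.
2. The ten‑membered carbocycle is closed at C3–C4 by a Ni/Cr Nozaki–Hiyama–Kishi reaction between a Z‑vinyl iodide and an aldehyde.
3. The key late union forms C7–C8: a Zn Barbier allylation joins an eight‑carbon 3‑(bromomethyl)butenolide (C4–C7, C11–C13, C15) with a seven‑carbon β,γ‑unsaturated aldehyde (C8–C10, C14, C1–C3). The C8 ester is then installed by Mitsunobu inversion with (2S,3S)‑epoxyangelic acid.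
4. The butenolide comes from (Z)‑3‑iodobut‑2‑enal by asymmetric vinylation, acylation with 2‑(bromomethyl)acrylic acid and RCM; the aldehyde from but‑3‑yn‑1‑ol by carboalumination and ethylene oxide; the acid from angelic acid by Sharpless epoxidation.
5. Ring order: acid oxirane (side branch) and γ‑lactone (RCM) first, then the ten‑membered carbocycle, last the 1,10‑oxirane.

Assumption: the SMILES is read as the (1R,3S,6R,7R,8R,10R,4Z)‑heliangolide with a (2S,3S)‑epoxyangelate; locants follow germacrane numbering (ring C1–C10, lactone C11–C13, C14 on C10, C15 on C4), and (−)‑DAIB, D‑(−)‑diethyl tartrate and (R)‑CBS are taken to show their usual facial sense.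

## Route

**West fragment (butenolide)**

Step 1
Reactants: 1 methyl but‑2‑ynoate
Product: 2 methyl (2Z)‑3‑iodobut‑2‑enoate
Conditions: NaI, AcOH, 115 °C
Reagents that add atoms: sodium iodide [Na+].[I-]
Why: Conjugate hydroiodination of the ynoate (iodide Michael addition, then anti protonation) gives the Z β‑iodoenoate, placing iodine cis to the carbonyl carbon so that the later C3–C4 bond is cis to C6 across C4=C5.

Step 2
Reactants: 2 methyl (2Z)‑3‑iodobut‑2‑enoate
Product: 3 (2Z)‑3‑iodobut‑2‑en‑1‑ol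
Conditions: i‑Bu2AlH (2.2 equiv), CH2Cl2, −78 °C; aq. KNaC4H4O6 work‑up
Reagents that add atoms: none
Why: Hydride 1,2‑reduction of the ester to the allylic alcohol at low temperature leaves the vinyl iodide and its geometry untouched.

Step 3
Reactants: 3 (2Z)‑3‑iodobut‑2‑en‑1‑ol
Product: 4 (2Z)‑3‑iodobut‑2‑enal
Conditions: MnO2, CH2Cl2, rt, used at once
Reagents that add atoms: none
Why: Selective allylic oxidation under neutral heterogeneous conditions avoids Z/E isomerisation of the sensitive β‑iodoenal.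

Step 4
Reactants: 4 (2Z)‑3‑iodobut‑2‑enal
Product: 5 (3S,4Z)‑5‑iodohexa‑1,4‑dien‑3‑ol
Conditions: Zn(CH=CH2)2, (−)‑DAIB (5 mol %), toluene, −20 °C; aq. NH4Cl
Reagents that add atoms: divinylzinc C=C[Zn]C=C
Why: Amino‑alcohol‑catalysed enantioselective organozinc 1,2‑addition delivers the vinyl group to the Si face of the enal, setting the carbinol (the later C6) as S.

Step 5
Reactants: 5 (3S,4Z)‑5‑iodohexa‑1,4‑dien‑3‑ol; 6 2‑(bromomethyl)prop‑2‑enoic acid
Product: 7 (3S,4Z)‑5‑iodohexa‑1,4‑dien‑3‑yl 2‑(bromomethyl)prop‑2‑enoate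
Conditions: DCC, DMAP (cat.), CH2Cl2, 0 °C
Reagents that add atoms: none
Why: Steglich esterification acylates the secondary alcohol without touching the stereocentre or either halide.

Step 6
Reactants: 7 (3S,4Z)‑5‑iodohexa‑1,4‑dien‑3‑yl 2‑(bromomethyl)prop‑2‑enoate
Product: 8 (5S)‑3‑(bromomethyl)‑5‑[(1Z)‑2‑iodoprop‑1‑en‑1‑yl]furan‑2(5H)‑one
Conditions: second‑generation Grubbs catalyst RuCl2(=CHPh)(PCy3)(H2IMes) (5 mol %), toluene, 80 °C
Reagents that add atoms: none
Why: Ring‑closing metathesis between the acrylate and the vinyl group forms the five‑membered butenolide with loss of ethene, while the trisubstituted iodoalkene is inert and the stereocentre is not involved.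

**East fragment (aldehyde)**

Step 7
Reactants: 9 but‑3‑yn‑1‑ol
Product: 10 (but‑3‑yn‑1‑yloxy)(tert‑butyl)dimethylsilane
Conditions: TBSCl, imidazole, DMF, rt
Reagents that add atoms: tert‑butyldimethylsilyl chloride CC(C)(C)[Si](C)(C)Cl
Why: Standard silylation masks the alcohol (the later C8 oxygen) for the organoaluminium chemistry.

Step 8
Reactants: 10 (but‑3‑yn‑1‑yloxy)(tert‑butyl)dimethylsilane
Product: 13 (3E)‑6‑[(tert‑butyldimethylsilyl)oxy]‑4‑methylhex‑3‑en‑1‑ol, via alkenyldimethylalane 11 (not isolated), via lithium alkenyl(butyl)dimethylaluminate 12 (not isolated)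
Conditions: Me3Al, Cp2ZrCl2 (20 mol %), CH2Cl2, 0 °C to rt; evaporate; n‑BuLi, THF/hexane, −78 °C; ethylene oxide, −78 °C to rt
Reagents that add atoms: trimethylaluminium C[Al](C)C; n‑butyllithium [Li]CCCC (atoms retained only in 12); ethylene oxide C1CO1
Why: Negishi zirconium‑catalysed carboalumination adds methyl and aluminium syn across the alkyne (methyl on C10), and the derived alanate opens ethylene oxide with retention, so the C1=C10 alkene is formed as the pure E isomer.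

Step 9
Reactants: 13 (3E)‑6‑[(tert‑butyldimethylsilyl)oxy]‑4‑methylhex‑3‑en‑1‑ol
Product: 14 (3E)‑1‑[(tert‑butyldiphenylsilyl)oxy]‑6‑[(tert‑butyldimethylsilyl)oxy]‑4‑methylhex‑3‑ene
Conditions: TBDPSCl, imidazole, DMF, rt
Reagents that add atoms: tert‑butyldiphenylsilyl chloride CC(C)(C)[Si](Cl)(c1ccccc1)c1ccccc1
Why: Silylation protects the C3 oxygen with a group that survives the later removal of the primary TBS ether.

Step 10
Reactants: 14 (3E)‑1‑[(tert‑butyldiphenylsilyl)oxy]‑6‑[(tert‑butyldimethylsilyl)oxy]‑4‑methylhex‑3‑ene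
Product: 15 (3E)‑6‑[(tert‑butyldiphenylsilyl)oxy]‑3‑methylhex‑3‑en‑1‑ol
Conditions: PPTS (cat.), MeOH, rt
Reagents that add atoms: none
Why: Mild acid‑catalysed methanolysis cleaves the primary TBS ether far faster than the TBDPS ether, freeing only the C8 hydroxyl.

Step 11
Reactants: 15 (3E)‑6‑[(tert‑butyldiphenylsilyl)oxy]‑3‑methylhex‑3‑en‑1‑ol
Product: 16 (3E)‑6‑[(tert‑butyldiphenylsilyl)oxy]‑3‑methylhex‑3‑enal
Conditions: Dess–Martin periodinane, NaHCO3, CH2Cl2, 0 °C, used crude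
Reagents that add atoms: none
Why: Buffered Dess–Martin oxidation gives the β,γ‑unsaturated aldehyde without base‑ or acid‑induced migration of the alkene into conjugation.

**Acid branches**

Step 12
Reactants: 17 angelic acid [(2Z)‑2‑methylbut‑2‑enoic acid]
Product: 18 (2Z)‑2‑methylbut‑2‑en‑1‑ol
Conditions: LiAlH4, Et2O, 0 °C
Reagents that add atoms: none
Why: Hydride reduction of the carboxylic acid gives the allylic alcohol with the Z geometry intact.

Step 13
Reactants: 18 (2Z)‑2‑methylbut‑2‑en‑1‑ol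
Product: 19 [(2R,3S)‑2,3‑dimethyloxiran‑2‑yl]methanol
Conditions: Ti(OiPr)4, D‑(−)‑diethyl tartrate, t‑BuOOH, 4 Å MS, CH2Cl2, −20 °C
Reagents that add atoms: tert‑butyl hydroperoxide CC(C)(C)OO
Why: Sharpless asymmetric epoxidation with the D‑(−)‑tartrate delivers oxygen syn to one face of the Z allylic alcohol, giving the cis (2R,3S) epoxy alcohol that becomes the (2S,3S) acid.

Step 14
Reactants: 19 [(2R,3S)‑2,3‑dimethyloxiran‑2‑yl]methanol
Product: 20 (2S,3S)‑2,3‑dimethyloxirane‑2‑carboxylic acid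
Conditions: RuCl3·xH2O (cat.), NaIO4, CCl4/MeCN/H2O, rt
Reagents that add atoms: water O
Why: Catalytic RuO4 oxidation takes the primary alcohol to the acid through the aldehyde hydrate without opening the epoxide; the C2 descriptor changes from R to S only because of CIP priorities.

Step 15
Reactants: 21 benzaldehyde
Product: 22 benzoic acid
Conditions: Oxone (2KHSO5·KHSO4·K2SO4), DMF, rt
Reagents that add atoms: potassium peroxymonosulfate [K+].[O-]S(=O)(=O)OO
Why: Peroxymonosulfate adds to the aldehyde and hydride migration (Baeyer–Villiger‑type oxidation) gives the acid cleanly.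

**Union and end game**

Step 16
Reactants: 8 (5S)‑3‑(bromomethyl)‑5‑[(1Z)‑2‑iodoprop‑1‑en‑1‑yl]furan‑2(5H)‑one; 16 (3E)‑6‑[(tert‑butyldiphenylsilyl)oxy]‑3‑methylhex‑3‑enal
Product: 24 (4R,5S)‑4‑[(1S,3E)‑6‑[(tert‑butyldiphenylsilyl)oxy]‑1‑hydroxy‑3‑methylhex‑3‑en‑1‑yl]‑5‑[(1Z)‑2‑iodoprop‑1‑en‑1‑yl]‑3‑methylidenedihydrofuran‑2(3H)‑one, via allylzinc bromide 23 (not isolated)
Conditions: Zn dust, THF/sat. aq. NH4Cl, 0 °C to rt
Reagents that add atoms: zinc [Zn] (atoms retained only in 23)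
Why: Barbier‑type allylation in which allylzinc 23 reacts through its γ‑carbon (C7) in a closed six‑membered transition state, anti to the C6 iodopropenyl group (6,7‑trans lactone) and with the aldehyde chain equatorial, which sets C8 as S (7,8‑anti, the 8α alcohol), one inversion away from the target.

Step 17
Reactants: 24 the 8α alcohol; 20 (2S,3S)‑2,3‑dimethyloxirane‑2‑carboxylic acid
Product: 25 (1R,3E)‑6‑[(tert‑butyldiphenylsilyl)oxy]‑1‑[(2S,3R)‑2‑[(1Z)‑2‑iodoprop‑1‑en‑1‑yl]‑4‑methylidene‑5‑oxooxolan‑3‑yl]‑3‑methylhex‑3‑en‑1‑yl (2S,3S)‑2,3‑dimethyloxirane‑2‑carboxylate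
Conditions: PPh3, diisopropyl azodicarboxylate, toluene, 0 °C to rt
Reagents that add atoms: none
Why: Mitsunobu esterification, in which the C8 alkoxyphosphonium ion is displaced by the carboxylate in an SN2 reaction, inverts C8 to the required R (8β) configuration and leaves the epoxy acid stereocentres untouched.

Step 18
Reactants: 25 the C8 epoxyangelate silyl ether
Product: 26 (1R,3E)‑6‑hydroxy‑1‑[(2S,3R)‑2‑[(1Z)‑2‑iodoprop‑1‑en‑1‑yl]‑4‑methylidene‑5‑oxooxolan‑3‑yl]‑3‑methylhex‑3‑en‑1‑yl (2S,3S)‑2,3‑dimethyloxirane‑2‑carboxylate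
Conditions: Bu4NF, AcOH (1:1), THF, 0 °C to rt
Reagents that add atoms: none
Why: Acetic‑acid‑buffered fluoride desilylation frees the C3 hydroxyl without alkoxide addition to the α‑methylene lactone or opening of the epoxy ester.

Step 19
Reactants: 26 the C3 primary alcohol
Product: 27 (1R,3E)‑1‑[(2S,3R)‑2‑[(1Z)‑2‑iodoprop‑1‑en‑1‑yl]‑4‑methylidene‑5‑oxooxolan‑3‑yl]‑3‑methyl‑6‑oxohex‑3‑en‑1‑yl (2S,3S)‑2,3‑dimethyloxirane‑2‑carboxylate
Conditions: Dess–Martin periodinane, NaHCO3, CH2Cl2, 0 °C, used crude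
Reagents that add atoms: none
Why: Neutral hypervalent‑iodine oxidation gives the β,γ‑unsaturated C3 aldehyde without alkene migration or epimerisation.

Step 20
Reactants: 27 the seco iodo aldehyde
Product: 29 (6R,7R,8R,1(10)E,4Z)‑8‑{[(2S,3S)‑2,3‑dimethyloxiran‑2‑yl]carbonyloxy}‑3‑hydroxygermacra‑1(10),4,11(13)‑trien‑12,6‑olide as a C3 epimer mixture, via alkenylchromium dichloride 28 (not isolated)
Conditions: CrCl2 (10 equiv), NiCl2 (0.1 equiv), DMSO/THF 3:1, rt, 0.002 M, slow addition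
Reagents that add atoms: chromium dichloride Cl[Cr]Cl (atoms retained only in 28)
Why: Nozaki–Hiyama–Kishi macrocyclisation, in which the Z‑vinyl iodide adds oxidatively to zerovalent nickel, is transmetalated to trivalent chromium with retention of geometry and adds to the aldehyde, closes the ten‑membered ring at C3–C4; the C3 configuration is erased in step 21.

Step 21
Reactants: 29 the macrocyclic allylic alcohol mixture
Product: 30 (6R,7R,8R,1(10)E,4Z)‑8‑{[(2S,3S)‑2,3‑dimethyloxiran‑2‑yl]carbonyloxy}‑3‑oxogermacra‑1(10),4,11(13)‑trien‑12,6‑olide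
Conditions: Dess–Martin periodinane, NaHCO3, CH2Cl2, 0 °C
Reagents that add atoms: none
Why: Oxidation of both C3 epimers converges on one enone, so the selectivity of the ring closure does not matter.

Step 22
Reactants: 30 the macrocyclic enone
Product: 31 (3S,6R,7R,8R,1(10)E,4Z)‑8‑{[(2S,3S)‑2,3‑dimethyloxiran‑2‑yl]carbonyloxy}‑3‑hydroxygermacra‑1(10),4,11(13)‑trien‑12,6‑olide
Conditions: (R)‑2‑methyl‑CBS‑oxazaborolidine (0.3 equiv), catecholborane, toluene, −78 °C
Reagents that add atoms: none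
Why: Corey–Bakshi–Shibata reduction with the alkenyl carbon C4 as the large group and CH2‑2 as the small group delivers hydride under reagent control to give the 3S (3β) alcohol, and is 1,2‑selective in the presence of the lactone and esters.

Step 23
Reactants: 31 the 3β alcohol; 22 benzoic acid
Product: 32 (3S,6R,7R,8R,1(10)E,4Z)‑3‑benzoyloxy‑8‑{[(2S,3S)‑2,3‑dimethyloxiran‑2‑yl]carbonyloxy}germacra‑1(10),4,11(13)‑trien‑12,6‑olide
Conditions: DCC, DMAP, CH2Cl2, rt
Reagents that add atoms: none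
Why: Steglich esterification acylates the only free hydroxyl with retention at C3.

Step 24
Reactants: 32 the triene benzoate
Product: 33 (1R,3S,6R,7R,8R,10R,4Z)‑3‑benzoyloxy‑1,10‑epoxy‑8‑{[(2S,3S)‑2,3‑dimethyloxiran‑2‑yl]carbonyloxy}germacra‑4,11(13)‑dien‑12,6‑olide (CNP0324463.3)
Conditions: mCPBA (1.05 equiv), NaHCO3, CH2Cl2, 0 °C
Reagents that add atoms: 3‑chloroperoxybenzoic acid OOC(=O)c1cccc(Cl)c1
Why: Prilezhaev epoxidation attacks the only electron‑rich, unhindered alkene (C4=C5 is flanked by two acyloxy carbons, C11=C13 is conjugated), and syn delivery to its exposed outer face, with the C14 methyl pointing β as in germacranolide conformers, gives the trans 1β,10α‑oxirane (1R,10R).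

## Compound list

1 | methyl but‑2‑ynoate | CC#CC(=O)OC | starting material
2 | methyl (2Z)‑3‑iodobut‑2‑enoate | C/C(I)=C/C(=O)OC | intermediate
3 | (2Z)‑3‑iodobut‑2‑en‑1‑ol | C/C(I)=C/CO | intermediate
4 | (2Z)‑3‑iodobut‑2‑enal | C/C(I)=C/C=O | intermediate
5 | (3S,4Z)‑5‑iodohexa‑1,4‑dien‑3‑ol | C=C[C@H](O)/C=C(/C)I | intermediate
6 | 2‑(bromomethyl)prop‑2‑enoic acid | C=C(CBr)C(=O)O | starting material
7 | (3S,4Z)‑5‑iodohexa‑1,4‑dien‑3‑yl 2‑(bromomethyl)prop‑2‑enoate | C=C[C@H](OC(=O)C(=C)CBr)/C=C(/C)I | intermediate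
8 | (5S)‑3‑(bromomethyl)‑5‑[(1Z)‑2‑iodoprop‑1‑en‑1‑yl]furan‑2(5H)‑one | BrCC1=C[C@@H](/C=C(/C)I)OC1=O | intermediate
9 | but‑3‑yn‑1‑ol | C#CCCO | starting material
10 | (but‑3‑yn‑1‑yloxy)(tert‑butyl)dimethylsilane | C#CCCO[Si](C)(C)C(C)(C)C | intermediate
11 | [(1E)‑4‑[(tert‑butyldimethylsilyl)oxy]‑2‑methylbut‑1‑en‑1‑yl]dimethylalane | C[Al](C)/C=C(\C)CCO[Si](C)(C)C(C)(C)C | intermediate (not isolated)
12 | lithium butyl[(1E)‑4‑[(tert‑butyldimethylsilyl)oxy]‑2‑methylbut‑1‑en‑1‑yl]dimethylaluminate | [Li+].CCCC[Al-](C)(C)/C=C(\C)CCO[Si](C)(C)C(C)(C)C | intermediate (not isolated)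
13 | (3E)‑6‑[(tert‑butyldimethylsilyl)oxy]‑4‑methylhex‑3‑en‑1‑ol | OCC/C=C(\C)CCO[Si](C)(C)C(C)(C)C | intermediate
14 | (3E)‑1‑[(tert‑butyldiphenylsilyl)oxy]‑6‑[(tert‑butyldimethylsilyl)oxy]‑4‑methylhex‑3‑ene | CC(C)(C)[Si](c1ccccc1)(c1ccccc1)OCC/C=C(\C)CCO[Si](C)(C)C(C)(C)C | intermediate
15 | (3E)‑6‑[(tert‑butyldiphenylsilyl)oxy]‑3‑methylhex‑3‑en‑1‑ol | CC(C)(C)[Si](c1ccccc1)(c1ccccc1)OCC/C=C(\C)CCO | intermediate
16 | (3E)‑6‑[(tert‑butyldiphenylsilyl)oxy]‑3‑methylhex‑3‑enal | CC(C)(C)[Si](c1ccccc1)(c1ccccc1)OCC/C=C(\C)CC=O | intermediate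
17 | angelic acid, (2Z)‑2‑methylbut‑2‑enoic acid | C/C=C(/C)C(=O)O | starting material
18 | (2Z)‑2‑methylbut‑2‑en‑1‑ol | C/C=C(/C)CO | intermediate
19 | [(2R,3S)‑2,3‑dimethyloxiran‑2‑yl]methanol | OC[C@@]1(C)O[C@H]1C | intermediate
20 | (2S,3S)‑2,3‑dimethyloxirane‑2‑carboxylic acid | OC(=O)[C@@]1(C)O[C@H]1C | intermediate
21 | benzaldehyde | O=Cc1ccccc1 | starting material
22 | benzoic acid | OC(=O)c1ccccc1 | intermediate
23 | {[(5S)‑5‑[(1Z)‑2‑iodoprop‑1‑en‑1‑yl]‑2‑oxo‑2,5‑dihydrofuran‑3‑yl]methyl}zinc bromide | Br[Zn]CC1=C[C@@H](/C=C(/C)I)OC1=O | intermediate (not isolated)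
24 | Barbier adduct, 8α alcohol (germacrane locants 6S,7R,8S) | C=C1C(=O)O[C@H](/C=C(/C)I)[C@H]1[C@@H](O)CC(/C)=C/CCO[Si](c2ccccc2)(c2ccccc2)C(C)(C)C | intermediate
25 | C8 (2S,3S)‑epoxyangelate, silyl ether (6S,7R,8R) | C=C1C(=O)O[C@H](/C=C(/C)I)[C@H]1[C@H](OC(=O)[C@@]2(C)O[C@H]2C)CC(/C)=C/CCO[Si](c3ccccc3)(c3ccccc3)C(C)(C)C | intermediate
26 | C3 primary alcohol (6S,7R,8R) | C=C1C(=O)O[C@H](/C=C(/C)I)[C@H]1[C@H](OC(=O)[C@@]2(C)O[C@H]2C)CC(/C)=C/CCO | intermediate
27 | seco iodo aldehyde (6S,7R,8R) | C=C1C(=O)O[C@H](/C=C(/C)I)[C@H]1[C@H](OC(=O)[C@@]2(C)O[C@H]2C)CC(/C)=C/CC=O | intermediate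
28 | alkenylchromium dichloride from 27 | C=C1C(=O)O[C@H](/C=C(/C)[Cr](Cl)Cl)[C@H]1[C@H](OC(=O)[C@@]2(C)O[C@H]2C)CC(/C)=C/CC=O | intermediate (not isolated)
29 | macrocyclic C3 alcohol, epimer mixture at C3 (6R,7R,8R) | C=C1C(=O)O[C@@H]2/C=C(/C)C(O)C/C=C(\C)C[C@@H](OC(=O)[C@@]3(C)O[C@H]3C)[C@@H]12 | intermediate
30 | macrocyclic C3 enone (6R,7R,8R) | C=C1C(=O)O[C@@H]2/C=C(/C)C(=O)C/C=C(\C)C[C@@H](OC(=O)[C@@]3(C)O[C@H]3C)[C@@H]12 | intermediate
31 | (3S)‑allylic alcohol (3S,6R,7R,8R) | C=C1C(=O)O[C@@H]2/C=C(/C)[C@@H](O)C/C=C(\C)C[C@@H](OC(=O)[C@@]3(C)O[C@H]3C)[C@@H]12 | intermediate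
32 | triene benzoate (3S,6R,7R,8R) | C=C1C(=O)O[C@@H]2/C=C(/C)[C@@H](OC(=O)c3ccccc3)C/C=C(\C)C[C@@H](OC(=O)[C@@]3(C)O[C@H]3C)[C@@H]12 | intermediate
33 | CNP0324463.3, (1R,3S,6R,7R,8R,10R,4Z) | C=C1C(=O)O[C@@H]2/C=C(/C)[C@@H](OC(=O)c3ccccc3)C[C@H]3O[C@]3(C)C[C@@H](OC(=O)[C@@]3(C)O[C@H]3C)[C@@H]12 | target

## Step count and risks

Total step count: 24. Longest linear sequence: 15 steps (steps 1–6, then 16–24).

**Step 17 (Mitsunobu inversion at C8).** The carbinol is hindered and sits next to the lactone ring carbon, so elimination towards C7 or incomplete inversion can compete. The fallback separates activation from displacement. It sets out from 24: ClCH2SO2Cl and pyridine give the C8 chloromethanesulfonate F1. Acid 20 is converted with Cs2CO3 into caesium (2S,3S)‑2,3‑dimethyloxirane‑2‑carboxylate F2. F2 then displaces the sulfonate of F1 (18‑crown‑6, toluene, 50 °C) in an SN2 reaction with inversion, and the route is rejoined at 25.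

**Step 20 (Nozaki–Hiyama–Kishi closure of the ten‑membered ring).** Ring strain, oligomerisation and long exposure of the epoxy ester to chromium salts are the concerns. The fallback closes the ring as a ketone by thioester–vinyl iodide coupling. It sets out from 27: NaClO2, NaH2PO4 and 2‑methylbut‑2‑ene give the seco acid F3. 2,2'‑Dipyridyl disulfide and PPh3 give the S‑(pyridin‑2‑yl) thioester F4. F4 is cyclised with NiBr2(dtbbpy) (cat.), Cp2ZrCl2 as additive and Zn in 1,3‑dimethyl‑2‑imidazolidinone at high dilution, which gives enone 30 directly; the route is rejoined at 30 and step 21 is no longer needed.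

**Step 24 (face selectivity of the last epoxidation).** If the peracid attacks the other face of the 1(10) alkene, the 1α,10β‑oxirane results. The fallback uses a halohydrin, which places the oxygen on the face opposite to electrophilic attack. It sets out from 32: N‑bromosuccinimide in THF/H2O forms the bromonium ion on the face the peracid prefers, and water opens it at the tertiary C10 from the other side to give the (1S,10R)‑bromohydrin F5. DBU in CH2Cl2 at 0 °C then closes the oxirane by displacement of bromide with inversion at C1, and the route is rejoined at 33.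

## Further compounds

F1 | step 17 | C8 chloromethanesulfonate of 24 (6S,7S,8S) | C=C1C(=O)O[C@H](/C=C(/C)I)[C@H]1[C@@H](OS(=O)(=O)CCl)CC(/C)=C/CCO[Si](c2ccccc2)(c2ccccc2)C(C)(C)C
F2 | step 17 | caesium (2S,3S)‑2,3‑dimethyloxirane‑2‑carboxylate | [Cs+].[O-]C(=O)[C@@]1(C)O[C@H]1C
F3 | step 20 | seco acid from 27 (C3 carboxylic acid) | C=C1C(=O)O[C@H](/C=C(/C)I)[C@H]1[C@H](OC(=O)[C@@]2(C)O[C@H]2C)CC(/C)=C/CC(=O)O
F4 | step 20 | S‑(pyridin‑2‑yl) thioester of F3 | C=C1C(=O)O[C@H](/C=C(/C)I)[C@H]1[C@H](OC(=O)[C@@]2(C)O[C@H]2C)CC(/C)=C/CC(=O)Sc3ccccn3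
F5 | step 24 | (1S,10R)‑1‑bromo‑10‑hydroxy derivative of 32 | C=C1C(=O)O[C@@H]2/C=C(/C)[C@@H](OC(=O)c3ccccc3)C[C@H](Br)[C@](C)(O)C[C@@H](OC(=O)[C@@]3(C)O[C@H]3C)[C@@H]12
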